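**Retrosynthetic overview**

1. The 1,4-dialdehyde (C11 on C7, C12 on C8) is released last from a cyclic bis-acetal in which C11 and C12 share one oxygen; before that, the (Z)-cinnamate is made on the free 1β-hydroxyl by acylation with phenylpropiolic acid and cis-selective semi-hydrogenation.
2. Ring B is disconnected at C6–C7 (aldol; dehydration then gives C6=C7) and at C8a–C8 (radical conjugate addition). Both bonds form in one iron-hydride-initiated annulation of the monocyclic ring A aldehyde 9 with (5R)-5-menthyloxybutenolide 10, which supplies C7, C8, C11 and C12.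
3. Enabling feature: C8a is a fully substituted ring carbon that carries a methyl group and lies gamma to C6. Written as an exocyclic methylene gamma,delta to a C6 aldehyde, it becomes a tertiary radical by hydrogen-atom transfer (the hydrogen completes the methyl), and the C7(CHO)–C8(CHO) unit is a masked 4-oxobutenoate whose alpha carbon C7 closes onto C6.
4. Ring A is bought, not built: 1,2-dimethylcyclohexa-1,4-diene already holds C1–C4, C4a, C8a and both vinylic methyls. Dihydroxylation, desymmetrising silylation (sets C1), oxidation, alkylation at C4a and methylenation of C8a lead to 9.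
5. Order of ring formation: ring A (starting material), then a temporary lactone ring and ring B together (step 7); the lactone-derived ring is opened in the last step.

Key step: step 7

Assumption: butenolide 10 is taken as purchasable (otherwise one step from 5-hydroxyfuran-2(5H)-one and (−)-menthol); atom numbers C1–C8a, C11 (on C7) and C12 (on C8) are those of the target decalin throughout, and β means the face of the C8a methyl group.

**Route**

Step 1
Reactants: 1 1,2-dimethylcyclohexa-1,4-diene
Product: 2 cis-4,5-dimethylcyclohex-4-ene-1,2-diol (meso)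
Conditions: OsO4 (1 mol %), N-methylmorpholine N-oxide, acetone/H2O, 0 °C
Reagents that add atoms: N-methylmorpholine N-oxide (C[N+]1([O-])CCOCC1), water (O)
Why: Catalytic osmium tetroxide syn-dihydroxylation should take the accessible cis-disubstituted alkene much faster than the hindered tetrasubstituted one and give the meso cis-diol (no stereocentre is fixed yet).

Step 2
Reactants: 2 cis-4,5-dimethylcyclohex-4-ene-1,2-diol
Product: 3 (1S,6R)-6-{[tert-butyl(dimethyl)silyl]oxy}-3,4-dimethylcyclohex-3-en-1-ol
Conditions: TBSCl, iPr2NEt, chiral amino-acid-derived N-methylimidazole silylation catalyst (20 mol %), THF, −40 °C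
Reagents that add atoms: tert-butyl(chloro)dimethylsilane (CC(C)(C)[Si](C)(C)Cl)
Why: Catalytic enantioselective mono-silylation of a meso 1,2-diol (desymmetrisation): the hydrogen-bonding catalyst delivers the silyl group to one enantiotopic hydroxyl and so fixes the future C1 as R, the catalyst enantiomer being chosen accordingly.

Step 3
Reactants: 3 (1S,6R)-6-{[tert-butyl(dimethyl)silyl]oxy}-3,4-dimethylcyclohex-3-en-1-ol
Product: 4 (6R)-6-{[tert-butyl(dimethyl)silyl]oxy}-3,4-dimethylcyclohex-3-en-1-one
Conditions: Dess–Martin periodinane, NaHCO3, CH2Cl2, 0 °C to rt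
Reagents that add atoms: none
Why: Dess–Martin oxidation under buffered, non-enolising conditions should give the α-silyloxy ketone (future C8a carbonyl) without loss of the C1 centre or migration of the β,γ double bond.

Step 4
Reactants: 4 (6R)-6-{[tert-butyl(dimethyl)silyl]oxy}-3,4-dimethylcyclohex-3-en-1-one; 5 2-bromo-N-methoxy-N-methylacetamide
Product: 7 N-methoxy-N-methyl-2-[(1S,5R)-5-{[tert-butyl(dimethyl)silyl]oxy}-2,3-dimethyl-6-oxocyclohex-2-en-1-yl]acetamide, via trans-alkylated ketone 6 (not isolated)
Conditions: LiN(iPr)2, THF, −78 °C; 5, DMPU, −78 to −40 °C; then LiN(SiMe3)2, −78 °C; then AcOH, −78 °C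
Reagents that add atoms: none
Why: Kinetic enolate alkylation followed by deprotonation and kinetic protonation: the base removes the allylic C4a proton (away from the silyloxy carbon), the dienolate is alkylated at its α carbon C4a anti to the pseudoaxial C1 silyloxy group, and re-enolisation with protonation from that same less hindered face places the hydrogen anti and the side chain cis to the C1 oxygen (C4a = S).

Step 5
Reactants: 7 N-methoxy-N-methyl-2-[(1S,5R)-5-{[tert-butyl(dimethyl)silyl]oxy}-2,3-dimethyl-6-oxocyclohex-2-en-1-yl]acetamide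
Product: 8 N-methoxy-N-methyl-2-[(1S,5R)-5-{[tert-butyl(dimethyl)silyl]oxy}-2,3-dimethyl-6-methylidenecyclohex-2-en-1-yl]acetamide
Conditions: Zn, CH2Br2, TiCl4, THF/CH2Cl2, 0 °C to rt
Reagents that add atoms: dibromomethane (BrCBr)
Why: Lombardo–Takai methylenation: the non-basic gem-dimetallic titanium reagent should convert the hindered, easily enolised ketone into the exocyclic alkene without epimerising C4a or touching the Weinreb amide.

Step 6
Reactants: 8 N-methoxy-N-methyl-2-[(1S,5R)-5-{[tert-butyl(dimethyl)silyl]oxy}-2,3-dimethyl-6-methylidenecyclohex-2-en-1-yl]acetamide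
Product: 9 2-[(1S,5R)-5-{[tert-butyl(dimethyl)silyl]oxy}-2,3-dimethyl-6-methylidenecyclohex-2-en-1-yl]acetaldehyde
Conditions: iBu2AlH, THF, −78 °C; aq. KNaC4H4O6 work-up
Reagents that add atoms: none
Why: Reduction of a Weinreb amide stops at the aldehyde because the chelated tetrahedral aluminium adduct collapses only on work-up.

Step 7
Reactants: 9 2-[(1S,5R)-5-{[tert-butyl(dimethyl)silyl]oxy}-2,3-dimethyl-6-methylidenecyclohex-2-en-1-yl]acetaldehyde; 10 (5R)-5-{[(1R,2S,5R)-5-methyl-2-(propan-2-yl)cyclohexyl]oxy}furan-2(5H)-one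
Product: 11 tricyclic hydroxy lactone (trans-decalin with 1β-silyloxy and 6β-hydroxy groups and a cis-fused 12-menthyloxy γ-lactone at C7/C8)
Conditions: Fe(acac)3 (0.5 equiv), PhSiH3 (2.5 equiv), 10 (2 equiv), EtOH/ethylene glycol 5:1, 0 °C to rt
Reagents that add atoms: none
Why: Iron hydride generated from Fe(acac)3 and PhSiH3 transfers a hydrogen atom to the CH2 terminus of the exocyclic alkene of 9 (this hydrogen completes the angular methyl group), the tertiary C8a radical adds to C4 of butenolide 10 (C8 of the target) in a Giese addition, divalent iron reduces the resulting α-acyl radical to the lactone enolate and regenerates trivalent iron, and the enolate carbon C7 adds to the C6 aldehyde in a 6-(enolexo)-exo-trig aldol that closes ring B. The closest known reaction type is the hydrogen-atom-transfer-initiated radical–polar crossover annulation of γ,δ-unsaturated aldehydes with enones and enals, together with the anti-selective radical addition to 5-alkoxybutenolides. C8a is controlled by ring A: the acceptor reaches the planar radical from the face opposite the 1-silyloxy group and the C4a side chain, so the methyl group ends up cis to both and the ring fusion becomes trans. C8 is controlled by the reagent: the radical enters anti to the menthyloxy group on the (5R) acetal carbon of 10, whatever the sense of ring A. C7 and C6 follow from the tether (the aldol can only take place on the enolate face that carries C8a, giving the cis-fused lactone) and from the chelated transition state (6-hydroxyl cis to C11), and both are erased in step 8. The step needs hydrogen-atom transfer to the accessible 1,1-disubstituted alkene in preference to the tetrasubstituted C3=C4 bond and to electron-poor 10, which sterics and polarity secure, and it needs aldol capture to outrun protonation of the enolate, which the intramolecular six-membered closure favours.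

Step 8
Reactants: 11 tricyclic hydroxy lactone
Product: 13 alkylidene lactone (C6=C7 conjugated with the C11 lactone carbonyl), via mesylate 12 (not isolated)
Conditions: MsCl, Et3N, CH2Cl2, 0 °C; then DBU, rt
Reagents that add atoms: none
Why: Mesylation and E1cB elimination (C7–H is α to the lactone carbonyl) should give the conjugated C6=C7 double bond, while C8, which carries no acidic hydrogen, is untouched.

Step 9
Reactants: 13 alkylidene lactone
Product: 15 cyclic bis-acetal (C11 methyl acetal and C12 menthyl acetal sharing the ring oxygen), via lactol 14 (not isolated)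
Conditions: iBu2AlH, CH2Cl2, −78 °C; then MeOH, PPTS, rt
Reagents that add atoms: methanol (CO)
Why: Partial reduction of the lactone to the lactol at low temperature, then acid-catalysed acetalisation through the allylic oxocarbenium ion, fixes C11 at the aldehyde oxidation level as a base-stable methyl acetal (an anomer mixture at C11 is expected and is of no consequence).

Step 10
Reactants: 15 cyclic bis-acetal
Product: 16 1β-alcohol
Conditions: Bu4NF, THF, 0 to 40 °C
Reagents that add atoms: none
Why: Fluoride-mediated desilylation frees the C1 hydroxyl; the bis-acetal is stable to the basic conditions.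

Step 11
Reactants: 16 1β-alcohol; 17 3-phenylprop-2-ynoic acid
Product: 18 1β-(3-phenylprop-2-ynoate)
Conditions: 17, DCC, DMAP (10 mol %), CH2Cl2, 0 °C to rt
Reagents that add atoms: none
Why: Steglich esterification of the hindered neopentylic C1 hydroxyl with a slim, linear alkynoic acid; no stereocentre is touched.

Step 12
Reactants: 18 1β-(3-phenylprop-2-ynoate)
Product: 19 1β-[(Z)-3-phenylprop-2-enoate] bis-acetal
Conditions: H2 (1 atm), Pd/CaCO3 poisoned with Pb(OAc)2 (Lindlar catalyst), quinoline, EtOAc, rt
Reagents that add atoms: none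
Why: Lindlar semi-hydrogenation adds hydrogen syn to the alkyne and should give the (Z)-cinnamate; the tri- and tetrasubstituted ring alkenes are not reduced by the poisoned catalyst.

Step 13
Reactants: 19 1β-[(Z)-3-phenylprop-2-enoate] bis-acetal
Product: 20 (1R,4aS,8R,8aS)-7,8-diformyl-3,4,8a-trimethyl-1,2,4a,5,8,8a-hexahydronaphthalen-1-yl (2Z)-3-phenylprop-2-enoate
Conditions: 1 M aq. HCl/THF 1:4, 0 °C to rt
Reagents that add atoms: water (O)
Why: Mild acid hydrolysis of the cyclic bis-acetal should release both aldehydes (C11 conjugated with C6=C7, C12 on C8) with methanol and menthol, under conditions chosen not to enolise C8 or cleave the ester.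

**Compound list**

1 | 1,2-dimethylcyclohexa-1,4-diene | CC1=C(C)CC=CC1 | starting material
2 | cis-4,5-dimethylcyclohex-4-ene-1,2-diol (meso) | CC1=C(C)C[C@H](O)[C@H](O)C1 | intermediate
3 | (1S,6R)-6-{[tert-butyl(dimethyl)silyl]oxy}-3,4-dimethylcyclohex-3-en-1-ol (silyl ether on the future C1) | CC1=C(C)C[C@H](O)[C@H](O[Si](C)(C)C(C)(C)C)C1 | intermediate
4 | (6R)-6-{[tert-butyl(dimethyl)silyl]oxy}-3,4-dimethylcyclohex-3-en-1-one (ketone at the future C8a) | CC1=C(C)CC(=O)[C@H](O[Si](C)(C)C(C)(C)C)C1 | intermediate
5 | 2-bromo-N-methoxy-N-methylacetamide | CON(C)C(=O)CBr | starting material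
6 | N-methoxy-N-methyl-2-[(1R,5R)-5-{[tert-butyl(dimethyl)silyl]oxy}-2,3-dimethyl-6-oxocyclohex-2-en-1-yl]acetamide (side chain trans to the silyloxy group) | CC1=C(C)[C@@H](CC(=O)N(C)OC)C(=O)[C@H](O[Si](C)(C)C(C)(C)C)C1 | intermediate
7 | N-methoxy-N-methyl-2-[(1S,5R)-5-{[tert-butyl(dimethyl)silyl]oxy}-2,3-dimethyl-6-oxocyclohex-2-en-1-yl]acetamide (side chain cis to the silyloxy group) | CC1=C(C)[C@H](CC(=O)N(C)OC)C(=O)[C@H](O[Si](C)(C)C(C)(C)C)C1 | intermediate
8 | N-methoxy-N-methyl-2-[(1S,5R)-5-{[tert-butyl(dimethyl)silyl]oxy}-2,3-dimethyl-6-methylidenecyclohex-2-en-1-yl]acetamide | CC1=C(C)[C@H](CC(=O)N(C)OC)C(=C)[C@H](O[Si](C)(C)C(C)(C)C)C1 | intermediate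
9 | 2-[(1S,5R)-5-{[tert-butyl(dimethyl)silyl]oxy}-2,3-dimethyl-6-methylidenecyclohex-2-en-1-yl]acetaldehyde | CC1=C(C)[C@H](CC=O)C(=C)[C@H](O[Si](C)(C)C(C)(C)C)C1 | intermediate
10 | (5R)-5-{[(1R,2S,5R)-5-methyl-2-(propan-2-yl)cyclohexyl]oxy}furan-2(5H)-one | O=C1C=C[C@H](O[C@@H]2C[C@H](C)CC[C@H]2C(C)C)O1 | starting material
11 | hydroxy lactone: trans-decalin (4aα-H, 8aβ-CH3), 3,4-dimethyl-3-ene, 1β-OTBS, 6β-OH, γ-lactone C11(=O)–O–C12 cis-fused at C7/C8 (7α-H, 8α-H), (12R)-menthyloxy | CC1=C(C)[C@@H]2C[C@H](O)[C@@H]3C(=O)O[C@@H](O[C@@H]4C[C@H](C)CC[C@H]4C(C)C)[C@@H]3[C@@]2(C)[C@H](O[Si](C)(C)C(C)(C)C)C1 | intermediate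
12 | 6β-methanesulfonate of 11 | CC1=C(C)[C@@H]2C[C@H](OS(C)(=O)=O)[C@@H]3C(=O)O[C@@H](O[C@@H]4C[C@H](C)CC[C@H]4C(C)C)[C@@H]3[C@@]2(C)[C@H](O[Si](C)(C)C(C)(C)C)C1 | intermediate
13 | alkylidene lactone: as 11 with C6=C7 in place of 6-OH and 7-H | CC1=C(C)[C@@H]2CC=C3C(=O)O[C@@H](O[C@@H]4C[C@H](C)CC[C@H]4C(C)C)[C@@H]3[C@@]2(C)[C@H](O[Si](C)(C)C(C)(C)C)C1 | intermediate
14 | lactol: as 13 with C11 as CH(OH) (anomer mixture, 11,12-trans anomer drawn) | CC1=C(C)[C@@H]2CC=C3[C@H](O)O[C@@H](O[C@@H]4C[C@H](C)CC[C@H]4C(C)C)[C@@H]3[C@@]2(C)[C@H](O[Si](C)(C)C(C)(C)C)C1 | intermediate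
15 | cyclic bis-acetal: C11 as CH(OCH3), C12 as CH(O-menthyl), shared ring oxygen, 1β-OTBS (C11 anomer mixture, 11,12-trans anomer drawn) | CC1=C(C)[C@@H]2CC=C3[C@H](OC)O[C@@H](O[C@@H]4C[C@H](C)CC[C@H]4C(C)C)[C@@H]3[C@@]2(C)[C@H](O[Si](C)(C)C(C)(C)C)C1 | intermediate
16 | 1β-alcohol of the bis-acetal | CC1=C(C)[C@@H]2CC=C3[C@H](OC)O[C@@H](O[C@@H]4C[C@H](C)CC[C@H]4C(C)C)[C@@H]3[C@@]2(C)[C@H](O)C1 | intermediate
17 | 3-phenylprop-2-ynoic acid | OC(=O)C#Cc1ccccc1 | starting material
18 | 1β-(3-phenylprop-2-ynoate) of the bis-acetal | CC1=C(C)[C@@H]2CC=C3[C@H](OC)O[C@@H](O[C@@H]4C[C@H](C)CC[C@H]4C(C)C)[C@@H]3[C@@]2(C)[C@H](OC(=O)C#Cc5ccccc5)C1 | intermediate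
19 | 1β-[(Z)-3-phenylprop-2-enoate] of the bis-acetal | CC1=C(C)[C@@H]2CC=C3[C@H](OC)O[C@@H](O[C@@H]4C[C@H](C)CC[C@H]4C(C)C)[C@@H]3[C@@]2(C)[C@H](OC(=O)/C=C\c5ccccc5)C1 | intermediate
20 | (1R,4aS,8R,8aS)-7,8-diformyl-3,4,8a-trimethyl-1,2,4a,5,8,8a-hexahydronaphthalen-1-yl (2Z)-3-phenylprop-2-enoate | CC1=C(C)[C@@H]2CC=C(C=O)[C@H](C=O)[C@@]2(C)[C@H](OC(=O)/C=C\c2ccccc2)C1 | target

**Step count**

Total: 13 steps. Longest linear sequence: 13 steps (1 to 20); 5, 10 and 17 are purchased.

**Steps most likely to fail**

Step 7. The iron enolate may be protonated by the alcoholic solvent before it adds to the aldehyde (loss of the polar crossover), and reversible hydrogen-atom transfer may move the exocyclic alkene into the ring. The fallback separates the two bond formations and sets out from 8. The established reductive olefin–acceptor coupling (Fe(acac)3, PhSiH3, EtOH) of amide 8 with 10 needs no crossover and should give the open Giese adduct, amide lactone F1. Cp2Zr(H)Cl reduces the Weinreb amide in the presence of the lactone to the aldehyde lactone F2. Ring B is then closed in a discrete ionic step, a soft-enolisation aldol of the lactone onto the aldehyde with TiCl4 and Bu3N, which comes back to the route at 11.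

Step 4. Facial discrimination at C4a may be low or opposite in sense; alkylation and reprotonation are complementary, so a wrong bias inverts the outcome. Base may also move the β,γ double bond into conjugation. The fallback fixes the cis relationship by ring formation and sets out from 4. Alkylation of the enolate with methyl bromoacetate gives the methyl ester F3 as a C4a epimer mixture. HF·pyridine removes the silyl group and catalytic DBU then drives lactonisation, which only the cis isomer can undergo, so the mixture is funnelled through the enol into the bridged keto lactone F4. Lombardo–Takai methylenation gives the methylidene lactone F5, in which C4a can no longer epimerise. MeNH(OMe)·HCl with AlMe3 opens the lactone to the hydroxy Weinreb amide F6, and TBSOTf with 2,6-lutidine comes back to the route at 8.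

Step 11. Acylation of the neopentylic C1 hydroxyl (next to the quaternary C8a and peri to the C12 acetal) may be slow, and the nucleophilic catalyst may add to the activated ynoate. The fallback builds the cinnamate on the oxygen from a small acyl group and sets out from 16. Bromoacetyl bromide with pyridine gives the bromoacetate F7. Arbuzov reaction with P(OCH2CF3)3 gives the bis(trifluoroethyl) phosphonoacetate F8. Still–Gennari olefination with benzaldehyde (KN(SiMe3)2, 18-crown-6, THF, −78 °C) should give the (Z)-cinnamate directly and comes back to the route at 19, so step 12 is not needed.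

Further compounds
F1 | step 7 | open Giese adduct of 8 and 10: ring A with 8aβ-CH3, C8 carrying the saturated (12R)-menthyloxy γ-lactone, Weinreb amide side chain on C4a | CC1=C(C)[C@H](CC(=O)N(C)OC)[C@@](C)([C@@H]2CC(=O)O[C@H]2O[C@@H]3C[C@H](C)CC[C@H]3C(C)C)[C@H](O[Si](C)(C)C(C)(C)C)C1
F2 | step 7 | aldehyde lactone (F1 with CH2CHO in place of the amide side chain) | CC1=C(C)[C@H](CC=O)[C@@](C)([C@@H]2CC(=O)O[C@H]2O[C@@H]3C[C@H](C)CC[C@H]3C(C)C)[C@H](O[Si](C)(C)C(C)(C)C)C1
F3 | step 4 | methyl 2-[(5R)-5-{[tert-butyl(dimethyl)silyl]oxy}-2,3-dimethyl-6-oxocyclohex-2-en-1-yl]acetate (C1 epimer mixture) | CC1=C(C)C(CC(=O)OC)C(=O)[C@H](O[Si](C)(C)C(C)(C)C)C1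
F4 | step 4 | bridged keto lactone (δ-lactone between the C1 oxygen and the C4a acetic acid chain, C8a ketone) | CC1=C(C)[C@@H]2CC(=O)O[C@H](C1)C2=O
F5 | step 4 | bridged methylidene lactone | CC1=C(C)[C@@H]2CC(=O)O[C@H](C1)C2=C
F6 | step 4 | N-methoxy-N-methyl-2-[(1S,5R)-5-hydroxy-2,3-dimethyl-6-methylidenecyclohex-2-en-1-yl]acetamide | CC1=C(C)[C@H](CC(=O)N(C)OC)C(=C)[C@H](O)C1
F7 | step 11 | 1β-bromoacetate of the bis-acetal | CC1=C(C)[C@@H]2CC=C3[C@H](OC)O[C@@H](O[C@@H]4C[C@H](C)CC[C@H]4C(C)C)[C@@H]3[C@@]2(C)[C@H](OC(=O)CBr)C1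
F8 | step 11 | 1β-[bis(2,2,2-trifluoroethoxy)phosphoryl]acetate of the bis-acetal | CC1=C(C)[C@@H]2CC=C3[C@H](OC)O[C@@H](O[C@@H]4C[C@H](C)CC[C@H]4C(C)C)[C@@H]3[C@@]2(C)[C@H](OC(=O)CP(=O)(OCC(F)(F)F)OCC(F)(F)F)C1
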